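All runs stem from a simulated flask with made-up constants; noise was put on by code.

The step constants are not given, so anything quantitative has to come out of the runs.

| flask | starting material | second substrate | coupling partner | free catalyst | remark | time |
|---|---|---|---|---|---|---|
| Saturday's | 0.80 M | 1 equiv | 2 equiv | 0.25 mol% | run made earlier |  |
| Sunday's | 0.80 M | 1 equiv | 2 equiv | 0.38 mol% | run made earlier |  |
| Tuesday's | 1.2 M | 1 equiv | 2 equiv | 0.5 mol% | run made earlier |  |
| flask | 0.80 M | 1.00 equiv | 2.00 equiv | 0.5 mol% |  | 3.0 h |

| run | time / h | starting material / % | target / % |
|---|---|---|---|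
| Saturday's | 0.250 | 93.9 | 5.1 |
| Saturday's | 0.500 | 86.8 | 13.0 |
| Saturday's | 1.00 | 80.0 | 21.2 |
| Saturday's | 2.00 | 62.0 | 37.4 |
| Saturday's | 4.00 | 35.8 | 59.2 |
| Sunday's | 0.667 | 77.7 | 20.2 |
| Sunday's | 1.33 | 60.9 | 37.3 |
| Sunday's | 2.00 | 46.6 | 50.9 |
| Sunday's | 3.00 | 32.6 | 63.1 |
| Sunday's | 4.00 | 23.2 | 72.2 |
| Tuesday's | 0.250 | 83.9 | 16.2 |
| Tuesday's | 0.500 | 68.8 | 28.9 |
| Tuesday's | 1.00 | 48.4 | 50.2 |
| Tuesday's | 2.00 | 23.1 | 70.4 |
| Tuesday's | 4.00 | 5.0 | 75.5 |

(each reading ± 1 percentage point)

- the earlier runs were read with a standard deviation of 1 percentage point
- steps thought possible: coupling partner + catalyst intermediate A -> free catalyst + target; coupling partner + catalyst intermediate B -> free catalyst + second product; second substrate + free catalyst <-> catalyst intermediate B; starting material + free catalyst <-> catalyst intermediate A; free catalyst + target -> free catalyst + over-reaction product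
- the reaction counts as stopped when no species that holds the starting material changes by six tenths of a point or more over the second half of the time

* why nothing more happens at 3.0 h, or that something still does (the coupling partner has run out first / all of the starting material has reacted / no working catalyst is left / it is still moving / forward and back rates have come level)
* how much of the starting material has reacted by 3.0 h
* how much target there is at 3.0 h, in percent of the starting material charged
* how much over-reaction product there is at 3.0 h, in percent of the starting material charged
* amount of target if the flask were left three thousand times as long, in percent of the starting material charged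

Try a clock counted in catalyst. Your flask at 3.0 h has taken 12.0 mM·h, the catalyst dose, meaning charged catalyst concentration times elapsed time.

Tuesday's run, at 1.2 M, reached 12.0 mM·h at 2.00 h and read 23.1% starting material. Sunday's run, at 0.80 M and 0.38 mol%, reached 12.2 mM·h at 4.00 h and read 23.2%. At these equivalents, then, those two runs line up on dose, not on hours. The loss of starting material looks pseudo-first-order in dose, and Tuesday's reading gives a half-dose of 5.68 mM·h.

Your own reckoning therefore copies Tuesday's reading at the same dose. Conversion is 76.9% and target 70.4%, while Sunday's 72.2% shows the width of that figure. The gap in Tuesday's reading, 6.50%, you book as over-reaction product, since it is more than the 0.5 mol% loading that the catalyst forms can hold. Over the second half of the time your flask covers the dose Tuesday's run covered from 1.00 h to 2.00 h, when starting material fell from 48.4% to 23.1%, so it is still moving.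

The forecast gives 77% conversion (75% to 79%), 70% target (67% to 72.5%) and 7% over-reaction product (5% to 9.5%). It also says it is still moving, and it puts the long-time target at 0% on the ground “No deactivation step is listed”.

The flask gives 77.6% conversion, 70.7% target and 6.53% over-reaction product; it is still moving, and the long-time target is 0%.

    coupling partner + catalyst intermediate A → free catalyst + target (k = 1.40 L mol⁻¹ min⁻¹)
    coupling partner + catalyst intermediate B → free catalyst + second product (k = 7.60 L mol⁻¹ min⁻¹)
    second substrate + free catalyst ⇌ catalyst intermediate B (K = 11.0 L mol⁻¹, k = 9.60 L mol⁻¹ min⁻¹)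
    starting material + free catalyst ⇌ catalyst intermediate A (K = 200 L mol⁻¹, k = 11.0 L mol⁻¹ min⁻¹)
    free catalyst + target → free catalyst + over-reaction product (k = 1.00 L mol⁻¹ min⁻¹)

At its dose of 12.0 mM·h the flask stands 0.68 percentage points in conversion from Tuesday's reading. A neighbour flask with 0.85 mol% of free catalyst reaches 20.4 mM·h at the same time, a larger dose. The half-dose then leaves 8.30% starting material. That neighbour holds 6.93% starting material, 76.8% target and 15.8% over-reaction product.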